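**Plan**

Lettering: ring A is the syringyl arene; ring B the tetrahydrofuran O–C7–C8–C8'–C9'; ring C the tetrahydrofuran C7'–O–C9–C8–C8'; ring D the arene and ring E the dihydrofuran (O1, C2, C3) of the dihydrobenzofuran; ring F the guaiacyl arene.
Cuts: two silyl groups and one acetate come off first. Ring C is then cut at C7'–O and ring B at C8–C8', which unfolds the dioxabicyclo[3.3.0]octane into an acyclic epoxy cinnamyl ether. Next the C9'–O ether bond is cut (cinnamyl acetate 10 + epoxy alcohol 14), and last C2–C3 of ring E (aryldiazoacetate 7).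
Forward: ring E closes first by carbenoid C–H insertion. The two fragments are joined by allylic etherification. One flask then adds the epoxide unit C8–C9–O across C8'=C7', closing ring B (radical 5-exo) and, last of all, ring C (C7'–O).
Enabling feature: C7' is benzylic on ring D and para to the ring E oxygen O1, so it can carry first a stabilised radical and then a stabilised cation. The epoxide oxygen is released as an alkoxide on C9, cis to C7' on ring B and 1,4 to it.
Stereochemistry: cis C2/C3 come from a chiral dirhodium catalyst and C7 from a Sharpless kinetic resolution. C8, C8' and C7' are relayed from C7 in the key step.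

Key step: step 13

Assumption: the descriptors are taken as written, which means a cis (2S,3S) ring E and an exo,exo (7S,8R,7'S,8'R) bicycle, and Rh2(R-PTTL)4 (dirhodium tetrakis[N-phthaloyl-(R)-tert-leucinate]) is taken as the catalyst antipode that leads to this cis series.

**Route**

Step 1
Reactants: 1 vanillin (4-hydroxy-3-methoxybenzaldehyde)
Product: 2 3-methoxy-4-(triisopropylsilyloxy)benzaldehyde
Conditions: iPr3SiCl, imidazole, DMF, rt
Reagents that add atoms: triisopropylsilyl chloride, CC(C)[Si](Cl)(C(C)C)C(C)C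
Why: Silyl ether protection of the phenol gives a group that should survive hydride, Mitsunobu, carbenoid, zinc alkoxide and Cp2TiCl conditions and leaves with fluoride at the end.

Step 2
Reactants: 2 3-methoxy-4-(triisopropylsilyloxy)benzaldehyde
Product: 3 [3-methoxy-4-(triisopropylsilyloxy)phenyl]methanol
Conditions: NaBH4, MeOH, 0 °C
Reagents that add atoms: none
Why: Borohydride reduction of an aromatic aldehyde gives the benzylic alcohol and leaves the aryl silyl ether alone.

Step 3
Reactants: 3 [3-methoxy-4-(triisopropylsilyloxy)phenyl]methanol; 4 5-iodovanillin (4-hydroxy-3-iodo-5-methoxybenzaldehyde)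
Product: 5 3-iodo-5-methoxy-4-[3-methoxy-4-(triisopropylsilyloxy)benzyloxy]benzaldehyde
Conditions: PPh3, DIAD, THF, 0 °C to rt
Reagents that add atoms: none
Why: Mitsunobu etherification joins the acidic phenol 4 to the primary benzylic alcohol under neutral conditions that touch neither the aldehyde nor the iodide.

Step 4
Reactants: 5 3-iodo-5-methoxy-4-[3-methoxy-4-(triisopropylsilyloxy)benzyloxy]benzaldehyde
Product: 6 methyl (E)-3-{3-iodo-5-methoxy-4-[3-methoxy-4-(triisopropylsilyloxy)benzyloxy]phenyl}acrylate
Conditions: Ph3P=CHCO2Me, toluene, 80 °C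
Reagents that add atoms: methyl (triphenylphosphoranylidene)acetate, COC(=O)C=P(c1ccccc1)(c1ccccc1)c1ccccc1
Why: Wittig olefination with a stabilised ylide should give the E enoate, which holds C7'–C9' in a form too electron-poor to react with the later carbenoid.

Step 5
Reactants: 6 methyl (E)-3-{3-iodo-5-methoxy-4-[3-methoxy-4-(triisopropylsilyloxy)benzyloxy]phenyl}acrylate
Product: 7 ethyl 2-diazo-2-{3-methoxy-5-[(E)-2-(methoxycarbonyl)vinyl]-2-[3-methoxy-4-(triisopropylsilyloxy)benzyloxy]phenyl}acetate
Conditions: N2CHCO2Et, Pd(PPh3)4 (5 mol %), Ag2CO3 (0.5 equiv), Et3N, toluene, rt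
Reagents that add atoms: ethyl diazoacetate, CCOC(=O)C=[N+]=[N-]
Why: Palladium-catalysed cross-coupling of an aryl iodide with the C–H bond of a diazoacetate keeps the diazo group at room temperature, and the C–I bond is the only site of oxidative addition.

Step 6
Reactants: 7 ethyl 2-diazo-2-{3-methoxy-5-[(E)-2-(methoxycarbonyl)vinyl]-2-[3-methoxy-4-(triisopropylsilyloxy)benzyloxy]phenyl}acetate
Product: 8 ethyl (2S,3R)-7-methoxy-5-[(E)-2-(methoxycarbonyl)vinyl]-2-[3-methoxy-4-(triisopropylsilyloxy)phenyl]-2,3-dihydrobenzofuran-3-carboxylate (2,3-cis)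
Conditions: Rh2(R-PTTL)4 (1 mol %), toluene, −60 °C
Reagents that add atoms: none
Why: Intramolecular 1,5 C–H insertion of a donor/acceptor rhodium carbenoid into the electron-rich benzylic ether C–H bond closes ring E, and the concerted transition state in the chiral pocket of the catalyst should give the kinetic cis product and fix C2 and C3 together, while the electron-poor enoate is not cyclopropanated.

Step 7
Reactants: 8 ethyl (2S,3R)-cis-dihydrobenzofuran diester
Product: 9 (E)-3-{(2S,3S)-3-(hydroxymethyl)-7-methoxy-2-[3-methoxy-4-(triisopropylsilyloxy)phenyl]-2,3-dihydrobenzofuran-5-yl}prop-2-en-1-ol (2,3-cis diol)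
Conditions: iBu2AlH (6 equiv), CH2Cl2, −78 °C; aq potassium sodium tartrate
Reagents that add atoms: none
Why: Hydride reduction of both esters at low temperature (1,2-reduction of the enoate) avoids enolisation at C3, so the cis relationship should be kept (the descriptor at C3 changes only by priority).

Step 8
Reactants: 9 cis diol
Product: 10 diacetate of 9 (cinnamyl acetate and C3–CH2OAc, 2S,3S)
Conditions: Ac2O, pyridine, DMAP (cat.), CH2Cl2, 0 °C
Reagents that add atoms: acetic anhydride, CC(=O)OC(C)=O
Why: Exhaustive acetylation needs no differentiation of the two hydroxyls, because the cinnamyl acetate later acts as the leaving group and the saturated primary acetate as a protecting group.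

Step 9
Reactants: 11 syringaldehyde (4-hydroxy-3,5-dimethoxybenzaldehyde)
Product: 12 3,5-dimethoxy-4-(triisopropylsilyloxy)benzaldehyde
Conditions: iPr3SiCl, imidazole, DMAP (cat.), DMF, 50 °C
Reagents that add atoms: triisopropylsilyl chloride, CC(C)[Si](Cl)(C(C)C)C(C)C
Why: Silyl ether protection of the hindered phenol, helped by gentle heating, matches the protecting group of the other fragment.

Step 10
Reactants: 12 3,5-dimethoxy-4-(triisopropylsilyloxy)benzaldehyde
Product: 13 (±)-1-[3,5-dimethoxy-4-(triisopropylsilyloxy)phenyl]prop-2-en-1-ol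
Conditions: CH2=CHMgBr, THF, −78 to 0 °C; aq NH4Cl
Reagents that add atoms: vinylmagnesium bromide, C=C[Mg]Br
Why: Grignard addition to the aldehyde gives the aryl vinyl carbinol as a racemate, and C7 is left for resolution in the next step.

Step 11
Reactants: 13 (±)-1-[3,5-dimethoxy-4-(triisopropylsilyloxy)phenyl]prop-2-en-1-ol
Product: 14 (R)-[3,5-dimethoxy-4-(triisopropylsilyloxy)phenyl][(S)-oxiran-2-yl]methanol
Conditions: Ti(OiPr)4, D-(−)-diisopropyl tartrate, tBuOOH (0.45 equiv), 4 Å MS, CH2Cl2, −20 °C
Reagents that add atoms: tert-butyl hydroperoxide, CC(C)(C)OO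
Why: In the Sharpless kinetic resolution with the D-(−)-tartrate the (S)-carbinol should be epoxidised much faster than its mirror image and give the erythro epoxy alcohol, so stopping short of half conversion fixes C7 (R here, 7S in the target by priority change), the slow (R)-alcohol is separated, and the epoxide centre C8 is of no consequence later.

Step 12
Reactants: 14 epoxy alcohol; 10 diacetate
Product: 16 (E)-cinnamyl ether of 14 carrying the cis ring E unit of 10 (7R,8S; 2S,3S), via zinc bis-alkoxide 15 (not isolated)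
Conditions: 14, Et2Zn (0.5 equiv), THF, 0 °C; then 10, Pd(OAc)2 (5 mol %), 2-(di-tert-butylphosphino)biphenyl (7.5 mol %), THF, rt
Reagents that add atoms: none
Why: In this Tsuji–Trost allylic etherification with a zinc alkoxide as oxygen nucleophile, zerovalent palladium formed in the flask ionises only the cinnamyl acetate, the alkoxide attacks the unsubstituted terminus of the syn π-allyl complex to give the linear E ether, and the weakly basic medium should leave the epoxide, the primary acetate and the existing stereocentres untouched.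

Step 13
Reactants: 16 epoxy cinnamyl ether
Product: 19 bis-silyl acetate of the target (exo,exo furofuran 7S,8R,7'S,8'R; cis ring E 2S,3S), via bis-titanated tetrahydrofuran 17 (not isolated), via benzylic iodide 18 (not isolated)
Conditions: Cp2TiCl2 (2.5 equiv), Zn dust, THF, rt, the green Cp2TiCl solution added slowly to 16; then I2 (1.2 equiv), THF, rt to 45 °C
Reagents that add atoms: none
Why: Cp2TiCl, a trivalent titanium reagent made in the flask, opens the terminal epoxide by single-electron transfer to the secondary C8 radical (the oxygen stays on C9 as titanium alkoxide), this radical adds to C8' of the cinnamyl double bond, the C7' benzylic radical is caught by a second Cp2TiCl to give 17, and I2 turns the C–Ti bond into the benzylic iodide 18, which ionises with help from the para oxygen O1 and is captured by the C9 alkoxide. The closest known reaction type is the Nugent–RajanBabu reductive epoxide opening with radical cyclisation and iodine-induced etherification, which is established for epoxy cinnamyl ethers that lead to 2,6-diaryl-3,7-dioxabicyclo[3.3.0]octanes. Ring B closes 5-exo-trig (radical), and ring C, the last ring, closes 5-exo-tet at C7' with marked SN1 character, so that overall the unit C8–C9–O adds across C8'=C7'. C8 and C8' are set in a Beckwith–Houk chair-like transition state with ring A on C7 pseudo-equatorial, which places C9 trans to ring A and cis to C7', and the epoxide stereocentre, lost in the radical, does not matter. C7' is set in the C–O closure, where the planar benzylic cation is attacked with ring D turned to the convex face of the forming cis-bicyclooctane (exo aryl, 7'S), whatever the configuration of 17 and 18. The step needs opening of the epoxide towards the secondary radical (secured by the terminal epoxide), cyclisation faster than reduction of the radical (secured by the styrene-type acceptor and slow addition) and survival of cis ring E, acetate and silyl ethers (secured by the neutral, non-basic medium).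

Step 14
Reactants: 19 bis-silyl acetate of the target
Product: 20 bis-silyl ether of the target with free C3–CH2OH
Conditions: K2CO3 (0.2 equiv), MeOH, 0 °C
Reagents that add atoms: none
Why: Base-catalysed transesterification removes the primary acetate while both phenols are still silylated, so no phenoxide that could open ring E by a quinone methide path is present.

Step 15
Reactants: 20 bis-silyl ether of the target
Product: 21 target compound
Conditions: Bu4NF, AcOH (1:1), THF, 0 °C
Reagents that add atoms: none
Why: Fluoride desilylation buffered with acetic acid frees both phenols under nearly neutral conditions, which should leave the cis ring E and the benzylic ethers at C7 and C7' unchanged.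

**Compound list**

1 | vanillin | COc1cc(C=O)ccc1O | starting material
2 | 3-methoxy-4-(triisopropylsilyloxy)benzaldehyde | COc1cc(C=O)ccc1O[Si](C(C)C)(C(C)C)C(C)C | intermediate
3 | [3-methoxy-4-(triisopropylsilyloxy)phenyl]methanol | COc1cc(CO)ccc1O[Si](C(C)C)(C(C)C)C(C)C | intermediate
4 | 5-iodovanillin | COc1cc(C=O)cc(I)c1O | starting material
5 | 3-iodo-5-methoxy-4-[3-methoxy-4-(triisopropylsilyloxy)benzyloxy]benzaldehyde | COc1cc(C=O)cc(I)c1OCc1ccc(O[Si](C(C)C)(C(C)C)C(C)C)c(OC)c1 | intermediate
6 | methyl (E)-3-{3-iodo-5-methoxy-4-[3-methoxy-4-(triisopropylsilyloxy)benzyloxy]phenyl}acrylate | COC(=O)/C=C/c1cc(I)c(OCc2ccc(O[Si](C(C)C)(C(C)C)C(C)C)c(OC)c2)c(OC)c1 | intermediate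
7 | ethyl aryldiazoacetate | CCOC(=O)C(=[N+]=[N-])c1cc(/C=C/C(=O)OC)cc(OC)c1OCc1ccc(O[Si](C(C)C)(C(C)C)C(C)C)c(OC)c1 | intermediate
8 | ethyl (2S,3R)-cis-dihydrobenzofuran-3-carboxylate with 5-(E)-enoate | COc1cc([C@H]2Oc3c(OC)cc(/C=C/C(=O)OC)cc3[C@H]2C(=O)OCC)ccc1O[Si](C(C)C)(C(C)C)C(C)C | intermediate
9 | (2S,3S)-cis diol | COc1cc([C@H]2Oc3c(OC)cc(/C=C/CO)cc3[C@H]2CO)ccc1O[Si](C(C)C)(C(C)C)C(C)C | intermediate
10 | (2S,3S)-cis diacetate | COc1cc([C@H]2Oc3c(OC)cc(/C=C/COC(C)=O)cc3[C@H]2COC(C)=O)ccc1O[Si](C(C)C)(C(C)C)C(C)C | intermediate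
11 | syringaldehyde | COc1cc(C=O)cc(OC)c1O | starting material
12 | 3,5-dimethoxy-4-(triisopropylsilyloxy)benzaldehyde | COc1cc(C=O)cc(OC)c1O[Si](C(C)C)(C(C)C)C(C)C | intermediate
13 | (±)-1-[3,5-dimethoxy-4-(triisopropylsilyloxy)phenyl]prop-2-en-1-ol | C=CC(O)c1cc(OC)c(O[Si](C(C)C)(C(C)C)C(C)C)c(OC)c1 | intermediate
14 | (R)-[3,5-dimethoxy-4-(triisopropylsilyloxy)phenyl][(S)-oxiran-2-yl]methanol | O[C@H](c1cc(OC)c(O[Si](C(C)C)(C(C)C)C(C)C)c(OC)c1)[C@@H]1CO1 | intermediate
15 | zinc bis-alkoxide of 14 | [Zn](O[C@H](c1cc(OC)c(O[Si](C(C)C)(C(C)C)C(C)C)c(OC)c1)[C@@H]1CO1)O[C@H](c1cc(OC)c(O[Si](C(C)C)(C(C)C)C(C)C)c(OC)c1)[C@@H]1CO1 | intermediate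
16 | epoxy cinnamyl ether (7R,8S; 2S,3S) | COc1cc([C@H]2Oc3c(OC)cc(/C=C/CO[C@H](c4cc(OC)c(O[Si](C(C)C)(C(C)C)C(C)C)c(OC)c4)[C@@H]4CO4)cc3[C@H]2COC(C)=O)ccc1O[Si](C(C)C)(C(C)C)C(C)C | intermediate
17 | bis-titanated tetrahydrofuran (C7'–TiCp2Cl, C9–O–TiCp2Cl; Cp drawn σ-bonded; C7' undefined) | COc1cc([C@H]2Oc3c(OC)cc(C([C@H]4CO[C@H](c5cc(OC)c(O[Si](C(C)C)(C(C)C)C(C)C)c(OC)c5)[C@H]4CO[Ti](Cl)(C6C=CC=C6)C6C=CC=C6)[Ti](Cl)(C6C=CC=C6)C6C=CC=C6)cc3[C@H]2COC(C)=O)ccc1O[Si](C(C)C)(C(C)C)C(C)C | intermediate
18 | benzylic iodide (C7'–I, C9–O–TiCp2Cl; C7' undefined) | COc1cc([C@H]2Oc3c(OC)cc(C(I)[C@H]4CO[C@H](c5cc(OC)c(O[Si](C(C)C)(C(C)C)C(C)C)c(OC)c5)[C@H]4CO[Ti](Cl)(C6C=CC=C6)C6C=CC=C6)cc3[C@H]2COC(C)=O)ccc1O[Si](C(C)C)(C(C)C)C(C)C | intermediate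
19 | bis-silyl acetate of the target | COc1cc([C@H]2Oc3c(OC)cc([C@H]4OC[C@H]5[C@@H]4CO[C@@H]5c4cc(OC)c(O[Si](C(C)C)(C(C)C)C(C)C)c(OC)c4)cc3[C@H]2COC(C)=O)ccc1O[Si](C(C)C)(C(C)C)C(C)C | intermediate
20 | bis-silyl ether of the target | COc1cc([C@H]2Oc3c(OC)cc([C@H]4OC[C@H]5[C@@H]4CO[C@@H]5c4cc(OC)c(O[Si](C(C)C)(C(C)C)C(C)C)c(OC)c4)cc3[C@H]2CO)ccc1O[Si](C(C)C)(C(C)C)C(C)C | intermediate
21 | CNP0126146.1 | COc1cc([C@H]2Oc3c(OC)cc([C@H]4OC[C@H]5[C@@H]4CO[C@@H]5c4cc(OC)c(O)c(OC)c4)cc3[C@H]2CO)ccc1O | target

**Step count and risks**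

Total step count: 15. Longest linear sequence: 12 (steps 1–8 and 12–15).

Steps most likely to fail:

Step 13. The benzylic titanium species may be protonated or reduced before iodine reaches it. Iodine or traces of HI may also cause epimerisation at C2 of ring E or at C7'. The fallback sets out from 16 and comes back at 19. The Cp2TiCl cyclisation is run as in step 13 but quenched with aqueous NaH2PO4 instead of I2. This protonates the C7'–Ti bond and should give the monocyclic (2S,3R,4R)-2-aryl-3-hydroxymethyl-4-arylmethyl-tetrahydrofuran F1. Ring C is then closed in a separate operation by benzylic C–H oxidation with DDQ (CH2Cl2, 4 Å MS, 0 °C). Hydride abstraction from C7', activated by the para oxygen O1, gives the same cation, and the C9 hydroxyl captures it.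

Step 12. Attack of the hindered secondary alkoxide on the π-allyl complex may be sluggish. Payne-type migration or opening of the epoxide at zinc, or acyl transfer from the primary acetate, may compete. The fallback sets out from 9 and comes back at 21.
- Corey–Kim chlorination (NCS, Me2S, CH2Cl2, −20 °C) should convert only the allylic hydroxyl and give the cinnamyl chloride alcohol F2.
- Silylation (TBSOTf, 2,6-lutidine, CH2Cl2, −78 °C) gives the chloride silyl ether F3.
- Williamson etherification with the sodium alkoxide of 14 (NaH, Bu4NI, THF/DMF, 0 °C) gives the epoxy cinnamyl ether F4.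
- The conditions of step 13 give the tris-silyl furofuran F5.
- Bu4NF/AcOH removes all three silyl groups and gives 21.

Step 6. The methoxy group next to the benzyloxy group may disturb the fit in the catalyst pocket, with poor facial selectivity or erosion of the cis preference. The fallback sets out from 6 and comes back at 9. The coupling of step 5 is run with (R)-pantolactonyl diazoacetate F6, obtained from (R)-pantolactone, and gives the auxiliary-bearing aryldiazoacetate F7. The insertion then gives the cis pantolactonyl ester F8 together with a diastereomer rather than an enantiomer, so the unwanted isomer can be removed by crystallisation or chromatography. iBu2AlH cleaves the auxiliary reductively, reduces the enoate and gives 9.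

**Further compounds**

F1 | step 13 | (2S,3R,4R)-tetrahydrofuran with C9 hydroxymethyl and C7' methylene (acetate and two silyl ethers kept) | COc1cc([C@H]2Oc3c(OC)cc(C[C@H]4CO[C@H](c5cc(OC)c(O[Si](C(C)C)(C(C)C)C(C)C)c(OC)c5)[C@H]4CO)cc3[C@H]2COC(C)=O)ccc1O[Si](C(C)C)(C(C)C)C(C)C
F2 | step 12 | cinnamyl chloride alcohol (2S,3S) | COc1cc([C@H]2Oc3c(OC)cc(/C=C/CCl)cc3[C@H]2CO)ccc1O[Si](C(C)C)(C(C)C)C(C)C
F3 | step 12 | cinnamyl chloride tert-butyldimethylsilyl ether (2S,3S) | COc1cc([C@H]2Oc3c(OC)cc(/C=C/CCl)cc3[C@H]2CO[Si](C)(C)C(C)(C)C)ccc1O[Si](C(C)C)(C(C)C)C(C)C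
F4 | step 12 | epoxy cinnamyl ether with C3–CH2OTBS | COc1cc([C@H]2Oc3c(OC)cc(/C=C/CO[C@H](c4cc(OC)c(O[Si](C(C)C)(C(C)C)C(C)C)c(OC)c4)[C@@H]4CO4)cc3[C@H]2CO[Si](C)(C)C(C)(C)C)ccc1O[Si](C(C)C)(C(C)C)C(C)C
F5 | step 12 | tris-silyl ether of the target | COc1cc([C@H]2Oc3c(OC)cc([C@H]4OC[C@H]5[C@@H]4CO[C@@H]5c4cc(OC)c(O[Si](C(C)C)(C(C)C)C(C)C)c(OC)c4)cc3[C@H]2CO[Si](C)(C)C(C)(C)C)ccc1O[Si](C(C)C)(C(C)C)C(C)C
F6 | step 6 | (R)-pantolactonyl diazoacetate | CC1(C)COC(=O)[C@@H]1OC(=O)C=[N+]=[N-]
F7 | step 6 | (R)-pantolactonyl aryldiazoacetate | CC1(C)COC(=O)[C@@H]1OC(=O)C(=[N+]=[N-])c1cc(/C=C/C(=O)OC)cc(OC)c1OCc1ccc(O[Si](C(C)C)(C(C)C)C(C)C)c(OC)c1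
F8 | step 6 | (R)-pantolactonyl (2S,3R)-cis-dihydrobenzofuran-3-carboxylate | COc1cc([C@H]2Oc3c(OC)cc(/C=C/C(=O)OC)cc3[C@H]2C(=O)O[C@H]4C(=O)OCC4(C)C)ccc1O[Si](C(C)C)(C(C)C)C(C)C
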